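## Retrosynthetic overview
1. 19 ⇒ 18: the C5–OOH and the 4(15)-methylene come last, from a singlet-oxygen (Schenck) ene reaction on the α face of the Δ4 tetrasubstituted alkene.
2. 18 ⇒ 16: the 8β-OAc comes from α-face hydride delivery to the 8-ketone with in situ acetylation, so no free γ-hydroxy ester is present to lactonise.
3. 16 ⇒ 11 + 12 (key C7–C11 bond): C7 of the 8-ketone is turned into an acceptor (enolonium, a trivalent-iodine enolate). It is joined to the α-carbon of methyl acrylate, delivered as its zinc derivative, so the whole α-methylene ester arrives in one step.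
4. 11 ⇒ 7: the 3β-isobutyrate comes from axial hydride addition and acylation, followed by ketal removal and kinetic enol silane formation.
5. 7 ⇒ 1 + 3: ring B is bought (1). Ring A is closed second, by a chiral-imine Michael addition (sets C10) and an aldol condensation.

Numbering: eudesmane numbering is used for all bicyclic compounds. Ring A = C1–C5 + C10, ring B = C5–C10, CH3-14 is on C10, CH3-15 is on C4, and the side chain C11(=C13)–C12 is on C7. β is the face carrying CH3-14.

Assumption: 1 and 12 are bought as catalogue chemicals, and the about 90% ee from step 1 is raised to >98% ee by recrystallising 7 (not counted as a step).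

## Route

Step 1
Reactants: 1 7-methyl-1,4-dioxaspiro[4.5]decan-8-one (racemic); 2 (R)-1-phenylethylamine; 3 pent-1-en-3-one (ethyl vinyl ketone)
Product: 6 (R)-7-methyl-7-(3-oxopentyl)-1,4-dioxaspiro[4.5]decan-8-one, via ketimine 4 (not isolated), via Michael adduct ketimine 5 (not isolated)
Conditions: 2 (1.05 equiv), TsOH (1 mol%), PhMe, Dean–Stark reflux; then 3 (1.5 equiv), THF, 40 °C, 4 d; then 20% aq AcOH, rt, 2 h
Reagents that add atoms: water, O
Why: Chiral-imine (secondary-enamine) asymmetric Michael addition: 4 reacts through its more substituted enamine tautomer in a compact aza-ene-like transition state in which 3 approaches anti to the phenyl group, which converts racemic 1 into the C10 quaternary centre (R, CH3-14 β) in about 90% ee, and dilute AcOH then hydrolyses only the imine and leaves the dioxolane intact.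

Step 2
Reactants: 6 (R)-7-methyl-7-(3-oxopentyl)-1,4-dioxaspiro[4.5]decan-8-one
Product: 7 (10R)-11,12,13-trinoreudesm-4-ene-3,8-dione 8-ethylene ketal
Conditions: NaOMe (1 equiv), MeOH, 60 °C
Reagents that add atoms: none
Why: Intramolecular aldol condensation (ring-closing half of a Robinson annulation): the C4 enolate of the ethyl ketone attacks the C5 ketone to close six-membered ring A and dehydration gives the tetrasubstituted enone, while quaternary C10 cannot epimerise and the ketal is stable to base.

Step 3
Reactants: 7 (10R)-11,12,13-trinoreudesm-4-ene-3,8-dione 8-ethylene ketal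
Product: 9 (3S,10R)-3β-isobutyryloxy-11,12,13-trinoreudesm-4-en-8-one ethylene ketal, via lithium 3β-alkoxyaluminate 8 (not isolated)
Conditions: LiAlH(OtBu)3 (1.3 equiv), THF, 0 °C; then (iPrCO)2O (4 equiv), DMAP (0.2 equiv), 0 °C to rt
Reagents that add atoms: isobutyric anhydride, CC(C)C(=O)OC(=O)C(C)C
Why: Diastereoselective 1,2-reduction followed by in situ O-acylation of the aluminium alkoxide (reductive acylation): the bulky hydride adds axially from the α face, anti to CH3-14, as in steroidal 4-en-3-ones, which sets the pseudo-equatorial 3β-oxygen (3S), and trapping 8 directly avoids handling the acid-sensitive allylic alcohol.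

Step 4
Reactants: 9 (3S,10R)-3β-isobutyryloxy-11,12,13-trinoreudesm-4-en-8-one ethylene ketal
Product: 10 (3S,10R)-3β-isobutyryloxy-11,12,13-trinoreudesm-4-en-8-one
Conditions: PPTS (0.2 equiv), acetone/H2O 10:1, 50 °C
Reagents that add atoms: water, O
Why: Mild acid-catalysed ketal hydrolysis: PPTS in wet acetone cleaves the dioxolane but is too weak to ionise the allylic isobutyrate or to move the Δ4 alkene, which is γ,δ to the new C8 ketone, and no stereocentre is touched.

Step 5
Reactants: 10 (3S,10R)-3β-isobutyryloxy-11,12,13-trinoreudesm-4-en-8-one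
Product: 11 (3S,10R)-3β-isobutyryloxy-8-trimethylsilyloxy-11,12,13-trinoreudesma-4,7-diene
Conditions: Me3SiCl (1.5 equiv), then LiN(iPr)2 (1.1 equiv), THF, −78 °C; cold aq NaHCO3/pentane work-up, used crude
Reagents that add atoms: chlorotrimethylsilane, C[Si](C)(C)Cl
Why: Kinetic enolisation with internal silyl quench (regioselective silyl enol ether formation): the hindered amide removes the accessible H7 rather than the neopentyl H9 next to quaternary C10, and the ketone is deprotonated much faster than the tertiary α-CH of the isobutyrate, so only the Δ7 enol silane forms and no stereocentre is affected.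

Step 6
Reactants: 11 (3S,10R)-3β-isobutyryloxy-8-trimethylsilyloxy-11,12,13-trinoreudesma-4,7-diene; 12 methyl 2-bromoacrylate
Product: 16 methyl (3S,7R,10R)-3β-isobutyryloxy-8-oxoeudesma-4,11(13)-dien-12-oate (7αH; side chain β and equatorial), via vinylzinc reagent 13 (not isolated), via enolonium 14 (not isolated), via 7-epimer 15 (not isolated)
Conditions: PhI(OAc)2 (1.1 equiv), BF3·OEt2 (1.5 equiv), CH2Cl2, −78 °C, add 11, 5 min; then 13 (2.5 equiv, made from 12, Zn dust, LiCl, THF, 0 °C), −78 to −40 °C; aq NaHCO3; then DBU (5 mol%), CH2Cl2, 0 °C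
Reagents that add atoms: none
Why: Proposed new method: BF3-activated PhI(OAc)2 oxidises the enol silane to the discrete O-bound trivalent-iodine enolate 14, whose C7 is now an acceptor, and the Reformatsky-type vinylzinc/zinc allenolate 13 (donor at the ester α-carbon C11) expels iodobenzene either by SN2'-type attack at C7 or by ligand exchange at iodine and reductive ligand coupling, so two native donor carbons are joined and the complete α-methylene ester is installed at once; the closest known reaction types are the hypervalent-iodine umpolung α-alkylation of ketone enolates with dialkylzincs, the α-allylation of preformed enolonium species with allylsilanes and the α-vinylation of enolates with alkenyl(aryl)iodonium salts; stereoelectronic axial attack gives 7α-15, and because C7 is α to the ketone, catalytic DBU equilibrates it to the equatorial 7β-isomer 16 (7R).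

Step 7
Reactants: 16 methyl (3S,7R,10R)-3β-isobutyryloxy-8-oxoeudesma-4,11(13)-dien-12-oate
Product: 18 methyl (3S,7R,8R,10R)-8β-acetoxy-3β-isobutyryloxyeudesma-4,11(13)-dien-12-oate, via lithium 8β-alkoxyaluminate 17 (not isolated)
Conditions: LiAlH(OtBu)3 (1.3 equiv), THF, −40 to −20 °C; then pyridine (3 equiv), DMAP (1 equiv), Ac2O (6 equiv), −40 to 0 °C
Reagents that add atoms: acetic anhydride, CC(=O)OC(C)=O
Why: Substrate-controlled ketone reduction with in situ acetylation of the aluminium alkoxide (reductive acetylation): axial CH3-14 blocks the β (axial) trajectory at C8, so hydride arrives from the α face and gives the axial 8β-oxygen (8R) cis to the C7 side chain, LiAlH(OtBu)3 leaves the two esters and the acrylate untouched, and capping 17 before any free alkoxide or alcohol is released prevents closure to the cis-8,12-lactone.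

Step 8
Reactants: 18 methyl (3S,7R,8R,10R)-8β-acetoxy-3β-isobutyryloxyeudesma-4,11(13)-dien-12-oate
Product: 19 methyl (3S,5S,7R,8R,10R)-8β-acetoxy-5α-hydroperoxy-3β-isobutyryloxyeudesma-4(15),11(13)-dien-12-oate (target)
Conditions: O2, tetraphenylporphyrin (0.5 mol%), visible light, CH2Cl2, −20 °C; no reductive work-up, cold silica gel
Reagents that add atoms: oxygen, O=O
Why: Schenck ene reaction: singlet oxygen attacks only the electron-rich Δ4 alkene (the acrylate is too electron-poor) from the α face, because CH3-14 and both acyloxy groups shield the β face, and it bonds to C5 while abstracting an H of CH3-15, since on that face H6α is equatorial and misaligned, C10 bears no H and H3α is deactivated by its geminal acyloxy group, which sets the 5α-OOH (5S) and the 4(15)-methylene together.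

## Compound list
1 | 7-methyl-1,4-dioxaspiro[4.5]decan-8-one (racemic) | CC1CC2(CCC1=O)OCCO2 | starting material
2 | (R)-1-phenylethylamine | C[C@@H](N)c1ccccc1 | starting material
3 | pent-1-en-3-one (ethyl vinyl ketone) | C=CC(=O)CC | starting material
4 | N-[(R)-1-phenylethyl] ketimine of 1 | CC1CC2(CCC1=N[C@H](C)c3ccccc3)OCCO2 | intermediate
5 | N-[(R)-1-phenylethyl] ketimine of 6 (quaternary carbon R) | CCC(=O)CC[C@]1(C)CC2(CCC1=N[C@H](C)c3ccccc3)OCCO2 | intermediate
6 | (R)-7-methyl-7-(3-oxopentyl)-1,4-dioxaspiro[4.5]decan-8-one | CCC(=O)CC[C@]1(C)CC2(CCC1=O)OCCO2 | intermediate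
7 | (10R)-11,12,13-trinoreudesm-4-ene-3,8-dione 8-ethylene ketal, i.e. (8a'R)-5',8a'-dimethyl-3',4',8',8a'-tetrahydro-1'H-spiro[1,3-dioxolane-2,2'-naphthalen]-6'(7'H)-one | O1CCOC12CCC3=C(C)C(=O)CC[C@]3(C)C2 | intermediate
8 | lithium tri-tert-butoxy(3β-alkoxy)aluminate from 7 | O1CCOC12CCC3=C(C)[C@@H](O[Al-](OC(C)(C)C)(OC(C)(C)C)OC(C)(C)C)CC[C@]3(C)C2.[Li+] | intermediate
9 | (3S,10R)-3β-isobutyryloxy-11,12,13-trinoreudesm-4-en-8-one ethylene ketal | O1CCOC12CCC3=C(C)[C@@H](OC(=O)C(C)C)CC[C@]3(C)C2 | intermediate
10 | (3S,10R)-3β-isobutyryloxy-11,12,13-trinoreudesm-4-en-8-one | O=C1CCC2=C(C)[C@@H](OC(=O)C(C)C)CC[C@]2(C)C1 | intermediate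
11 | (3S,10R)-3β-isobutyryloxy-8-trimethylsilyloxy-11,12,13-trinoreudesma-4,7-diene | C[Si](C)(C)OC1=CCC2=C(C)[C@@H](OC(=O)C(C)C)CC[C@]2(C)C1 | intermediate
12 | methyl 2-bromoacrylate | C=C(Br)C(=O)OC | starting material
13 | [1-(methoxycarbonyl)vinyl]zinc bromide | C=C([Zn]Br)C(=O)OC | intermediate
14 | O-[acetoxy(phenyl)iodanyl] Δ7-enolate of 10 (enolonium, BF3-activated) | CC(=O)OI(c3ccccc3)OC1=CCC2=C(C)[C@@H](OC(=O)C(C)C)CC[C@]2(C)C1 | intermediate
15 | methyl (3S,7S,10R)-3β-isobutyryloxy-8-oxoeudesma-4,11(13)-dien-12-oate (7-epimer, side chain α and axial) | C=C(C(=O)OC)[C@@H]1CC2=C(C)[C@@H](OC(=O)C(C)C)CC[C@]2(C)CC1=O | intermediate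
16 | methyl (3S,7R,10R)-3β-isobutyryloxy-8-oxoeudesma-4,11(13)-dien-12-oate | C=C(C(=O)OC)[C@H]1CC2=C(C)[C@@H](OC(=O)C(C)C)CC[C@]2(C)CC1=O | intermediate
17 | lithium tri-tert-butoxy(8β-alkoxy)aluminate from 16 | C=C(C(=O)OC)[C@H]1CC2=C(C)[C@@H](OC(=O)C(C)C)CC[C@]2(C)C[C@H]1O[Al-](OC(C)(C)C)(OC(C)(C)C)OC(C)(C)C.[Li+] | intermediate
18 | methyl (3S,7R,8R,10R)-8β-acetoxy-3β-isobutyryloxyeudesma-4,11(13)-dien-12-oate | C=C(C(=O)OC)[C@H]1CC2=C(C)[C@@H](OC(=O)C(C)C)CC[C@]2(C)C[C@H]1OC(C)=O | intermediate
19 | methyl (3S,5S,7R,8R,10R)-8β-acetoxy-5α-hydroperoxy-3β-isobutyryloxyeudesma-4(15),11(13)-dien-12-oate | C=C(C(=O)OC)[C@H]1C[C@@]2(OO)C(=C)[C@@H](OC(=O)C(C)C)CC[C@]2(C)C[C@H]1OC(C)=O | target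

## Step count and risks
Total step count: 8. Longest linear sequence: 8 (1 → 19; reagent 13 is made in situ within step 6).

**Step 6 (key coupling).**
- Risks: 13 may be oxidised to its homodimer; acetate may capture 14 (α-acetoxylation); the homoallylic Δ4 alkene may attack C7 to give 5,7-cyclo products; DBU may push the alkene into conjugation (C7=C11).
- Fallback: it sets out from 11 and returns at 16. It replaces the vinyl metal with a stabilised carbanion followed by methylenation.
- NIS in THF at −78 °C gives the axial 7α-iodo ketone F1, a halide-type enolonium equivalent.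
- SN2 displacement with inversion by the sodium salt of trimethyl phosphonoacetate (NaH, DMF, 0 °C) gives the 7β-phosphonoacetate F2.
- Horner–Wadsworth–Emmons methylenation of F2 with aqueous formaldehyde and K2CO3 gives 16, with C7 kept equatorial under the basic conditions.

**Step 7 (reductive acetylation).**
- Risks: the hindered axial aluminate may acetylate more slowly than it lactonises; some 8α-alcohol may form.
- Fallback: it sets out from 16 and returns at 18. It accepts the lactone instead of fighting it.
- NaBH4/CeCl3·7H2O in MeOH gives the 8β-hydroxy ester F3, which is allowed to close completely to the cis-fused α-methylene lactone F4. This also removes any 8α-isomer, which is separable.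
- One equivalent of LiOH in THF/H2O at 0 °C opens the lactone in preference to the hindered isobutyrate and gives the lithium hydroxy-carboxylate F5.
- MeI in DMF alkylates the carboxylate under non-acidic conditions to give F3 again. Ac2O/DMAP is added to the same flask to give 18.

**Step 8 (Schenck ene).**
- Risks: competing 4-hydroperoxy-Δ5 or Δ3 enol-ester regioisomers, and slow reaction of the acyloxy-deactivated alkene.
- Fallback: it sets out from 18 and returns at 19. It builds the C5–O bond by epoxidation and exchanges OH for OOH at the end.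
- mCPBA attacks only the tetrasubstituted alkene, from the α face, to give the 4α,5α-epoxide F6.
- Diethylaluminium 2,2,6,6-tetramethylpiperidide (PhMe, 0 °C) removes a CH3-15 proton in a syn-elimination and gives the 5α-hydroxy-4(15)-ene F7.
- Anhydrous ethereal H2O2 with catalytic TsOH at 0 °C exchanges the tertiary allylic OH through the allyl cation. The cation is captured axially at C5 on the α face to give 19.

Further compounds
F1 | step 6 | (3S,7R,10R)-7α-iodo-3β-isobutyryloxy-11,12,13-trinoreudesm-4-en-8-one | I[C@@H]1CC2=C(C)[C@@H](OC(=O)C(C)C)CC[C@]2(C)CC1=O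
F2 | step 6 | methyl 11-(dimethoxyphosphoryl)-3β-isobutyryloxy-8-oxo-13-noreudesm-4-en-12-oate (7αH, C11 epimer mixture) | COC(=O)C(P(=O)(OC)OC)[C@H]1CC2=C(C)[C@@H](OC(=O)C(C)C)CC[C@]2(C)CC1=O
F3 | step 7 | methyl 8β-hydroxy-3β-isobutyryloxyeudesma-4,11(13)-dien-12-oate | C=C(C(=O)OC)[C@H]1CC2=C(C)[C@@H](OC(=O)C(C)C)CC[C@]2(C)C[C@H]1O
F4 | step 7 | 3β-isobutyryloxyeudesma-4,11(13)-dien-8β,12-olide (cis-fused) | C=C3[C@H]1CC2=C(C)[C@@H](OC(=O)C(C)C)CC[C@]2(C)C[C@H]1OC3=O
F5 | step 7 | lithium 8β-hydroxy-3β-isobutyryloxyeudesma-4,11(13)-dien-12-oate | C=C(C(=O)[O-])[C@H]1CC2=C(C)[C@@H](OC(=O)C(C)C)CC[C@]2(C)C[C@H]1O.[Li+]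
F6 | step 8 | methyl 8β-acetoxy-4α,5α-epoxy-3β-isobutyryloxyeudesm-11(13)-en-12-oate | C=C(C(=O)OC)[C@H]1C[C@@]2(O3)[C@@]3(C)[C@@H](OC(=O)C(C)C)CC[C@]2(C)C[C@H]1OC(C)=O
F7 | step 8 | methyl 8β-acetoxy-5α-hydroxy-3β-isobutyryloxyeudesma-4(15),11(13)-dien-12-oate | C=C(C(=O)OC)[C@H]1C[C@@]2(O)C(=C)[C@@H](OC(=O)C(C)C)CC[C@]2(C)C[C@H]1OC(C)=O
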